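**Retrosynthetic plan**

1. Atom labels follow the atisane skeleton. The C15 enone with its C16=C17 methylene is traced back to a C15=C16 alkene carrying the C17 methyl, the C14 acetate to a ketone and C13 to a dimethyl ketal. The resulting bicyclo[2.2.2]octenone is cut at C8–C9 and C11–C12 (retro Diels–Alder).
2. Enabling feature: the ring C8–C14–C13–C12–C16–C15, with C17 on C16 and oxygen on C14, has the carbon and oxygen pattern of a 6-alkylated creosol. The C9(O-acyl)–C11 bridge is the C=CH2 unit of a 6-methylene δ-lactone attached to quaternary C10.
3. Further cuts: lactone O–C9 (oxidative lactonization of a vinyl acid), C5–C10 (Ireland–Claisen rearrangement of a geranyl ester), the ester C–O bond, and aryl C8–C7 (Negishi coupling). These lead to creosol, an ester-bearing alkylzinc bromide and geraniol.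
4. Forward order of rings: the arene comes from creosol, the δ-lactone closes in step 10, ring B and the bicyclo[2.2.2]octene close together in step 13, and no ring forms afterwards.
5. Stereochemistry: C5 and C10 come from the enantioselective Ireland–Claisen step (chiral boron controller, chair transition state). C8, C9 and C12 are relayed from C10 and C5 in the cycloaddition. C14 comes from a thermodynamically controlled electron-transfer reduction.

Key step: step 13

Assumption: the (S,S) antipode of the boron controller is taken to deliver the (2R,3R) acid; if its sense of induction is the opposite, the (R,R) reagent is used and nothing else changes.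

**Route**

Step 1
Reactants: 1 creosol
Product: 2 6-bromocreosol (2-bromo-6-methoxy-4-methylphenol)
Conditions: NBS (1.0 equiv), i-Pr2NH (10 mol%), CH2Cl2, 0 °C
Reagents that add atoms: N-bromosuccinimide, O=C1CCC(=O)N1Br
Why: Electrophilic aromatic bromination; with the para position blocked by the methyl group, the amine-mediated NBS bromination should go to the free position ortho to the phenol OH.

Step 2
Reactants: 2 6-bromocreosol
Product: 3 6-bromocreosol triisopropylsilyl ether
Conditions: TIPSOTf, 2,6-lutidine, CH2Cl2, 0 to 23 °C
Reagents that add atoms: triisopropylsilyl trifluoromethanesulfonate, CC(C)[Si](OS(=O)(=O)C(F)(F)F)(C(C)C)C(C)C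
Why: Silylation of the hindered phenol with the silyl triflate gives an aryl TIPS ether that should tolerate the organozinc, organolithium, peracid, periodic acid and chlorite steps and is removed later by fluoride.

Step 3
Reactants: 3 6-bromocreosol triisopropylsilyl ether; 4 (4-ethoxy-4-oxobutyl)zinc bromide
Product: 5 ethyl 4-[3-methoxy-5-methyl-2-(triisopropylsilyloxy)phenyl]butanoate
Conditions: Pd(OAc)2 (2 mol%), SPhos (4 mol%), THF, 23 to 50 °C
Reagents that add atoms: none
Why: Negishi coupling; zerovalent palladium formed from Pd(OAc)2 and SPhos inserts into the hindered aryl bromide, the ester-tolerant primary alkylzinc transmetalates, and reductive elimination forms the C7–C8 bond.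

Step 4
Reactants: 5 ethyl 4-arylbutanoate; 6 geraniol
Product: 7 geranyl 4-[3-methoxy-5-methyl-2-(triisopropylsilyloxy)phenyl]butanoate
Conditions: 6 (1.5 equiv), Ti(O-i-Pr)4 (10 mol%), toluene, reflux with slow distillation of the alcohol
Reagents that add atoms: none
Why: Titanium alkoxide-catalysed transesterification, driven by removal of ethanol, exchanges ethyl for geranyl under neutral conditions that leave the silyl ether and the E alkene untouched.

Step 5
Reactants: 7 geranyl 4-arylbutanoate
Product: 9 (2R,3R)-2-{2-[3-methoxy-5-methyl-2-(triisopropylsilyloxy)phenyl]ethyl}-3,7-dimethyl-3-vinyloct-6-enoic acid, via boron ketene acetal 8 (not isolated)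
Conditions: (4S,5S)-2-bromo-4,5-diphenyl-1,3-bis{[3,5-bis(trifluoromethyl)phenyl]sulfonyl}-1,3,2-diazaborolidine (pre-formed, 1.2 equiv), Et3N (1.5 equiv), toluene–hexane, −78 °C, then slow warming to 23 °C; aqueous work-up
Reagents that add atoms: none
Why: Enantioselective Ireland–Claisen rearrangement of the E(O) boron ketene acetal (C6 cis to the geranyloxy oxygen) through a chair transition state in which the E alkene of the geranyl unit holds C20 axial and the enolate geometry holds C6 axial, so that H5 ends anti to C20 across the new C5–C10 bond while the C2-symmetric diazaborolidine selects the enolate face and fixes both centres.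

Step 6
Reactants: 9 Claisen acid
Product: 10 (3R,4R)-3-{2-[3-methoxy-5-methyl-2-(triisopropylsilyloxy)phenyl]ethyl}-4,8-dimethyl-4-vinylnon-7-en-2-one
Conditions: MeLi (4 equiv), Et2O, 0 to 23 °C; inverse quench into cold 1 M HCl
Reagents that add atoms: methyllithium, [Li]C
Why: Addition of methyllithium to the lithium carboxylate stops at the dilithio gem-diolate, which releases the methyl ketone only on the acidic inverse quench (carboxylic acid to methyl ketone), so C4 is installed without over-addition and without touching C5.

Step 7
Reactants: 10 methyl ketone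
Product: 11 epoxy ketone (10 with the trisubstituted alkene as a 2,2-dimethyloxirane, both epimers at the oxirane CH)
Conditions: mCPBA (1.05 equiv), NaHCO3, CH2Cl2, 0 °C
Reagents that add atoms: 3-chloroperoxybenzoic acid, OOC(=O)c1cccc(Cl)c1
Why: Prilezhaev epoxidation; the electron-rich trisubstituted alkene should react with the peracid far faster than the monosubstituted vinyl group or the ketone (Baeyer–Villiger), and the new epoxide centre is cleaved in the next step.

Step 8
Reactants: 11 epoxy ketone
Product: 12 (4R,5R)-5-acetyl-7-[3-methoxy-5-methyl-2-(triisopropylsilyloxy)phenyl]-4-methyl-4-vinylheptanal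
Conditions: H5IO6 (1.2 equiv), THF–H2O, 0 to 23 °C
Reagents that add atoms: none
Why: Acid-promoted opening of the epoxide to the glycol followed in the same flask by periodate glycol cleavage (Malaprade reaction) releases acetone and leaves the C3 aldehyde, whose oxygen is the former epoxide oxygen.

Step 9
Reactants: 12 aldehyde
Product: 13 (4R,5R)-5-acetyl-7-[3-methoxy-5-methyl-2-(triisopropylsilyloxy)phenyl]-4-methyl-4-vinylheptanoic acid
Conditions: NaClO2, NaH2PO4, 2-methyl-2-butene, t-BuOH–H2O, 0 to 23 °C
Reagents that add atoms: sodium chlorite, [Na+].[O-]Cl=O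
Why: Pinnick oxidation converts the aldehyde to the acid without epimerizing C5, with 2-methyl-2-butene trapping the hypochlorous acid that could otherwise chlorinate the electron-rich arene or the vinyl group.

Step 10
Reactants: 13 acetyl vinyl acid
Product: 14 silyl-protected enol lactone, (5S)-5-methyl-6-methylidene-5-{(3R)-2-oxo-5-[3-methoxy-5-methyl-2-(triisopropylsilyloxy)phenyl]pentan-3-yl}tetrahydro-2H-pyran-2-one
Conditions: Pd(OAc)2 (10 mol%), NaOAc (2 equiv), O2 (1 atm), DMSO, 23 to 60 °C
Reagents that add atoms: none
Why: Wacker-type aerobic oxidative cyclization of an alkenoic acid, in which divalent palladium activates the vinyl group, the carboxylate adds to C9 by 6-exo acyloxypalladation, and beta-hydride elimination of the only available hydrogen (H9) gives the exocyclic C9=C11 enol lactone (quaternary C10 excludes an endocyclic isomer), with O2 in DMSO returning zerovalent palladium to the divalent state.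

Step 11
Reactants: 14 silyl-protected enol lactone
Product: 15 free phenol enol lactone (14 with OH in place of the silyloxy group)
Conditions: Bu4NF, AcOH (1:1), THF, 0 °C
Reagents that add atoms: none
Why: Fluoride cleavage of the aryl silyl ether, buffered with acetic acid so that neither phenoxide nor fluoride opens the acylating enol lactone or epimerizes C5.

Step 12
Reactants: 15 free phenol enol lactone
Product: 16 masked ortho-benzoquinone, 6,6-dimethoxy-4-methylcyclohexa-2,4-dien-1-one carrying at C2 the keto lactone side chain of 15
Conditions: PhI(OAc)2 (1.1 equiv), MeOH, 0 °C, 15 min; extraction into toluene, solution used at once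
Reagents that add atoms: methanol, CO
Why: Oxidative dearomatization of a 2-methoxyphenol by the hypervalent iodine reagent, in which the phenoxonium ion is captured by methanol at the methoxy-bearing carbon, where oxocarbenium stabilization is greatest, to give the 6,6-dimethoxy-2,4-dienone and not a para-quinol ether.

Step 13
Reactants: 16 masked ortho-benzoquinone
Product: 17 tetracyclic bicyclo[2.2.2]octenone adduct (C3 to O–C9 δ-lactone, acetyl on C5, C13 dimethyl ketal, C14 ketone, C15=C16 with the C17 methyl; H5 and the lactone oxygen anti to C20, lactone oxygen toward the C15=C16 bridge)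
Conditions: toluene (about 0.005 M), BHT (trace), argon, 80 to 110 °C
Reagents that add atoms: none
Why: Proposed new method: the electron-poor 2,4-dienone (C14=O, C8=C15, C16=C12, C13 ketal) should add the electron-rich enol ester in a concerted but asynchronous inverse-electron-demand [4+2] cycloaddition, the nucleophilic C11 methylene bonding ahead to C12 (the dienone terminus of largest LUMO coefficient) and C9 then closing onto C8, so the polarity of both partners agrees with the only regiochemistry the tether allows. The closest known reaction type is the intramolecular Diels–Alder reaction of 6,6-dimethoxycyclohexa-2,4-dienones that carry an alkene on a carbon tether at the carbon alpha to the carbonyl, together with the intermolecular ortho- and endo-selective addition of enol ethers and vinyl esters to the same dienones; an exocyclic enol lactone has not served as the tethered partner. Ring B closes through the C8–C9 bond as a six-membered ring over the four-atom tether C7–C6–C5–C10 (exo with respect to C9=C11, chair-like, C5 acetyl equatorial, C20 axial), and the bicyclo[2.2.2]octene closes as the bridged [4+2] ring C8–C9–C11–C12–C16–C15 across the C14–C13 bridge. C9 is controlled by C10: in the lactone half-chair the C5 arm and the C20 methyl lie on opposite faces of the enol plane, and the two-carbon link C6–C7 lets C8 reach only the face that carries C5, which makes lactone and ring B cis-fused with the lactone oxygen anti to C20. C8 and C12 follow from suprafacial addition to the dienone once that face is fixed and the acyloxy oxygen lies endo under the diene, toward the new C15=C16 bridge, while the bulky quaternary C10 takes the open exo side beneath the C14 carbonyl. The step therefore needs dienophile-face selectivity (secured by the lactone ring and tether), endo placement of the oxygen (favoured by secondary overlap and by the size difference between O and C10, but not enforced) and a cyclization faster than dienone dimerization (helped by the 2,4-dialkyl substitution and high dilution).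

Step 14
Reactants: 17 tetracyclic adduct
Product: 18 isopropenyl adduct (17 with the C4 acetyl converted to isopropenyl)
Conditions: Zn, CH2Br2, TiCl4 (pre-formed reagent), THF–CH2Cl2, 0 to 23 °C
Reagents that add atoms: dibromomethane, BrCBr
Why: Takai–Lombardo methylenation with the non-basic Zn/CH2Br2/TiCl4 reagent should convert only the accessible C4 methyl ketone, since the C14 ketone is buried between quaternary C8 and the C13 ketal, lactones do not react, and no basic ylide is present to enolize C5.

Step 15
Reactants: 18 isopropenyl adduct
Product: 19 13-deoxy ketone (18 with C13 as CH2)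
Conditions: SmI2 (5 equiv), THF–MeOH, −78 to 0 °C
Reagents that add atoms: none
Why: Reductive cleavage of alpha-alkoxy ketones by SmI2, in which two successive electron-transfer, elimination and protonation cycles through the C14 ketyl and samarium enolate remove both C13 methoxy groups, while the lactone and the unconjugated alkenes should be inert in the absence of water or amine activation.

Step 16
Reactants: 19 13-deoxy ketone
Product: 20 C14 alcohol (hydroxyl toward the C15=C16 bridge)
Conditions: SmI2 (2.5 equiv), H2O (about 20 equiv), THF, 0 °C, quenched as soon as the ketone is consumed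
Reagents that add atoms: none
Why: Electron-transfer reduction of the ketone by SmI2–H2O passes through a ketyl and an alpha-oxy organosamarium that should settle with the large O–Sm group on the open side facing the C15=C16 bridge, away from the syn-axial C20 methyl, so protonation gives the more stable C14 alcohol (the outcome of dissolving-metal, not hydride, reduction), while the limited reagent and short time spare the more slowly reduced δ-lactone.

Step 17
Reactants: 20 C14 alcohol
Product: 21 C14 acetate
Conditions: Ac2O, DMAP, pyridine, CH2Cl2, 23 °C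
Reagents that add atoms: acetic anhydride, CC(=O)OC(C)=O
Why: DMAP-catalysed acylation of the secondary C14 alcohol, the lactone and both alkenes being inert.

Step 18
Reactants: 21 C14 acetate
Product: 23 crotobarin, via C15 allylic hydroperoxide 22 (not isolated)
Conditions: O2, tetraphenylporphyrin (cat.), visible light, Ac2O, pyridine, DMAP (cat.), CH2Cl2, 0 to 23 °C
Reagents that add atoms: oxygen (as singlet oxygen), O=O
Why: Schenck ene reaction of singlet oxygen on the trisubstituted C15=C16 alkene, in which oxygen adds to C15 and only the C17 methyl can supply the allylic hydrogen (C8 is quaternary and a C12 bridgehead alkene is excluded by Bredt's rule) while the 1,1-disubstituted isopropenyl group reacts much more slowly, followed by in situ acetylation and elimination of the hydroperoxide (Kornblum–DeLaMare-type dehydration) to the C15 ketone flanked by the C16=C17 methylene.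

**Compound list**

1 | creosol (2-methoxy-4-methylphenol) | Cc1ccc(O)c(OC)c1 | starting material
2 | 6-bromocreosol (2-bromo-6-methoxy-4-methylphenol) | Cc1cc(Br)c(O)c(OC)c1 | intermediate
3 | 6-bromocreosol triisopropylsilyl ether | Cc1cc(Br)c(O[Si](C(C)C)(C(C)C)C(C)C)c(OC)c1 | intermediate
4 | (4-ethoxy-4-oxobutyl)zinc bromide | CCOC(=O)CCC[Zn]Br | starting material
5 | ethyl 4-[3-methoxy-5-methyl-2-(triisopropylsilyloxy)phenyl]butanoate | CCOC(=O)CCCc1cc(C)cc(OC)c1O[Si](C(C)C)(C(C)C)C(C)C | intermediate
6 | geraniol, (2E)-3,7-dimethylocta-2,6-dien-1-ol | CC(C)=CCC/C(C)=C/CO | starting material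
7 | geranyl 4-[3-methoxy-5-methyl-2-(triisopropylsilyloxy)phenyl]butanoate | CC(C)=CCC/C(C)=C/COC(=O)CCCc1cc(C)cc(OC)c1O[Si](C(C)C)(C(C)C)C(C)C | intermediate
8 | boron ketene acetal of 7 (E(O) geometry, C6 chain cis to the geranyloxy oxygen, boron held in the (4S,5S)-diazaborolidine) | Cc1cc(CC/C=C(\OC/C=C(C)/CCC=C(C)C)OB2N(S(=O)(=O)c3cc(C(F)(F)F)cc(C(F)(F)F)c3)[C@@H](c3ccccc3)[C@H](c3ccccc3)N2S(=O)(=O)c2cc(C(F)(F)F)cc(C(F)(F)F)c2)c(O[Si](C(C)C)(C(C)C)C(C)C)c(OC)c1 | intermediate
9 | (2R,3R)-2-{2-[3-methoxy-5-methyl-2-(triisopropylsilyloxy)phenyl]ethyl}-3,7-dimethyl-3-vinyloct-6-enoic acid | Cc1cc(CC[C@@H](C(=O)O)[C@](C=C)(C)CCC=C(C)C)c(O[Si](C(C)C)(C(C)C)C(C)C)c(OC)c1 | intermediate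
10 | (3R,4R)-3-{2-[3-methoxy-5-methyl-2-(triisopropylsilyloxy)phenyl]ethyl}-4,8-dimethyl-4-vinylnon-7-en-2-one | Cc1cc(CC[C@@H](C(C)=O)[C@](C=C)(C)CCC=C(C)C)c(O[Si](C(C)C)(C(C)C)C(C)C)c(OC)c1 | intermediate
11 | epoxy ketone, 10 with the trisubstituted alkene as a 2,2-dimethyloxirane (both epimers at the oxirane CH; C5 and C10 as in 10) | Cc1cc(CC[C@@H](C(C)=O)[C@](C=C)(C)CCC2OC2(C)C)c(O[Si](C(C)C)(C(C)C)C(C)C)c(OC)c1 | intermediate
12 | (4R,5R)-5-acetyl-7-[3-methoxy-5-methyl-2-(triisopropylsilyloxy)phenyl]-4-methyl-4-vinylheptanal | Cc1cc(CC[C@@H](C(C)=O)[C@](C=C)(C)CCC=O)c(O[Si](C(C)C)(C(C)C)C(C)C)c(OC)c1 | intermediate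
13 | (4R,5R)-5-acetyl-7-[3-methoxy-5-methyl-2-(triisopropylsilyloxy)phenyl]-4-methyl-4-vinylheptanoic acid | Cc1cc(CC[C@@H](C(C)=O)[C@](C=C)(C)CCC(=O)O)c(O[Si](C(C)C)(C(C)C)C(C)C)c(OC)c1 | intermediate
14 | silyl-protected enol lactone, (5S)-5-methyl-6-methylidene-5-{(3R)-2-oxo-5-[3-methoxy-5-methyl-2-(triisopropylsilyloxy)phenyl]pentan-3-yl}tetrahydro-2H-pyran-2-one | Cc1cc(CC[C@@H](C(C)=O)[C@]2(C)CCC(=O)OC2=C)c(O[Si](C(C)C)(C(C)C)C(C)C)c(OC)c1 | intermediate
15 | free phenol enol lactone, (5S)-5-[(3R)-5-(2-hydroxy-3-methoxy-5-methylphenyl)-2-oxopentan-3-yl]-5-methyl-6-methylidenetetrahydro-2H-pyran-2-one | Cc1cc(CC[C@@H](C(C)=O)[C@]2(C)CCC(=O)OC2=C)c(O)c(OC)c1 | intermediate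
16 | masked ortho-benzoquinone, 6,6-dimethoxy-4-methylcyclohexa-2,4-dien-1-one with the keto lactone side chain of 15 at C2 | CC1=CC(OC)(OC)C(=O)C(CC[C@@H](C(C)=O)[C@]2(C)CCC(=O)OC2=C)=C1 | intermediate
17 | tetracyclic Diels–Alder adduct: bicyclo[2.2.2]octenone (C14 ketone, C13 dimethyl ketal, C15=C16 with C17 methyl) fused to ring B and the C3/C9 δ-lactone, acetyl on C5; H5 and lactone O anti to C20, lactone O toward the C15=C16 bridge | CC1=C[C@]23CC[C@@H](C(C)=O)[C@]4(C)CCC(=O)O[C@@]42C[C@H]1C(OC)(OC)C3=O | intermediate
18 | isopropenyl adduct (17 with isopropenyl on C5) | CC1=C[C@]23CC[C@@H](C(=C)C)[C@]4(C)CCC(=O)O[C@@]42C[C@H]1C(OC)(OC)C3=O | intermediate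
19 | 13-deoxy ketone (18 with C13 as CH2, C14 ketone kept) | CC1=C[C@]23CC[C@@H](C(=C)C)[C@]4(C)CCC(=O)O[C@@]42C[C@H]1CC3=O | intermediate
20 | C14 alcohol (hydroxyl toward the C15=C16 bridge, H14 toward the C9–C11 bridge) | CC1=C[C@]23CC[C@@H](C(=C)C)[C@]4(C)CCC(=O)O[C@@]42C[C@H]1C[C@@H]3O | intermediate
21 | C14 acetate of 20 | CC1=C[C@]23CC[C@@H](C(=C)C)[C@]4(C)CCC(=O)O[C@@]42C[C@H]1C[C@@H]3OC(C)=O | intermediate
22 | C15 allylic hydroperoxide with C16=C17 methylene (C15 configuration not defined) | C=C1C(OO)[C@]23CC[C@@H](C(=C)C)[C@]4(C)CCC(=O)O[C@@]42C[C@H]1C[C@@H]3OC(C)=O | intermediate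
23 | crotobarin | C=C1C(=O)[C@]23CC[C@@H](C(=C)C)[C@]4(C)CCC(=O)O[C@@]42C[C@H]1C[C@@H]3OC(C)=O | target

**Step count**

Total: 18 steps. Longest linear sequence: 18 steps, from creosol 1 to crotobarin 23; the zinc reagent 4 and geraniol 6 enter as purchased.

**Steps most likely to fail**

Step 13 (cycloaddition). The tethered enol lactone is a weak, hindered 1,1-disubstituted dienophile. It may add so slowly that the dienone dimerizes or decomposes on heating, or it may add with the acyloxy oxygen exo. The fallback replaces the enol ester by a silyl enol ether, the class of electron-rich partner whose inverse-demand addition to these dienones is established, and closes the lactone afterwards. It sets out from 13 and returns at 18, so step 14 is not needed.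
- Esterification of 13 with Me3SiCHN2 (MeOH–toluene) gives methyl ester F1.
- Wittig methylenation of the C4 acetyl group (Ph3P=CH2, THF) gives isopropenyl ester F2. The methylenation is moved ahead because a second methyl ketone would be silylated as well, and because the silyl enol ether should cyclize at or below room temperature, where an unactivated isopropenyl group is a spectator.
- Wacker oxidation of the monosubstituted vinyl group (PdCl2, CuCl, O2, DMF–H2O) gives C9 methyl ketone F3.
- Bu4NF–AcOH gives phenol F4, and PhI(OAc)2 in MeOH gives dienone F5, whose ring carbonyl cannot enolize.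
- TBSOTf and Et3N (CH2Cl2, −78 °C) should therefore silylate only the C9 methyl ketone, giving silyl enol ether F6.
- On warming, F6 should cyclize through the same chair-like tether (isopropenyl equatorial, silyloxy group axial on ring B and anti to C20, oxygen endo) to silyl ether adduct F7.
- Bu4NF in THF then frees the tertiary C9 alkoxide, which lactonizes onto the methyl ester and gives 18.

Step 16 (C14 reduction). Protonation may occur without facial preference, or SmI2–H2O may also reduce the δ-lactone. The fallback separates reduction from stereocontrol. Ketone 19 is reduced with NaBH4 (MeOH, 0 °C) from the open face to the C14-epimeric alcohol F8 (hydroxyl toward the C9–C11 bridge). F8 is then equilibrated by reversible hydride transfer under Meerwein–Ponndorf–Verley/Oppenauer conditions (Al(O-i-Pr)3 with a little acetone in toluene–i-PrOH at reflux) to the less crowded epimer, which is 20.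

Step 10 (oxidative lactonization). Acyloxypalladation at the neopentyl-type vinyl group may be slow, leaving room for allylic oxidation or loss of the catalyst as palladium metal. The fallback makes the same enol lactone in two classical operations from 13. Iodolactonization (I2, NaHCO3, MeCN, 0 °C; 6-exo, carboxylate to C9) gives iodomethyl lactone F9 as a mixture of C9 epimers. Dehydroiodination with DBU (toluene, 80 °C), for which H9 is the only beta-hydrogen, returns the route at 14.

Further compounds
F1 | step 13 | methyl ester of 13 | Cc1cc(CC[C@@H](C(C)=O)[C@](C=C)(C)CCC(=O)OC)c(O[Si](C(C)C)(C(C)C)C(C)C)c(OC)c1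
F2 | step 13 | isopropenyl ester (F1 with isopropenyl on C5) | Cc1cc(CC[C@@H](C(=C)C)[C@](C=C)(C)CCC(=O)OC)c(O[Si](C(C)C)(C(C)C)C(C)C)c(OC)c1
F3 | step 13 | C9 methyl ketone (F2 with acetyl in place of vinyl on C10) | Cc1cc(CC[C@@H](C(=C)C)[C@](C(C)=O)(C)CCC(=O)OC)c(O[Si](C(C)C)(C(C)C)C(C)C)c(OC)c1
F4 | step 13 | phenol (F3 without the silyl group) | Cc1cc(CC[C@@H](C(=C)C)[C@](C(C)=O)(C)CCC(=O)OC)c(O)c(OC)c1
F5 | step 13 | dienone, 6,6-dimethoxy-4-methylcyclohexa-2,4-dien-1-one with the keto ester side chain of F4 at C2 | CC1=CC(OC)(OC)C(=O)C(CC[C@@H](C(=C)C)[C@](C(C)=O)(C)CCC(=O)OC)=C1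
F6 | step 13 | silyl enol ether (F5 with the C9 ketone as its tert-butyldimethylsilyl enol ether) | CC1=CC(OC)(OC)C(=O)C(CC[C@@H](C(=C)C)[C@](C(=C)O[Si](C)(C)C(C)(C)C)(C)CCC(=O)OC)=C1
F7 | step 13 | silyl ether adduct (bicyclo[2.2.2]octenone with C9 silyloxy group and open methyl ester chain on C10) | CC1=C[C@]23CC[C@@H](C(=C)C)[C@](C)(CCC(=O)OC)[C@@]2(O[Si](C)(C)C(C)(C)C)C[C@H]1C(OC)(OC)C3=O
F8 | step 16 | C14-epimeric alcohol (hydroxyl toward the C9–C11 bridge) | CC1=C[C@]23CC[C@@H](C(=C)C)[C@]4(C)CCC(=O)O[C@@]42C[C@H]1C[C@H]3O
F9 | step 10 | iodomethyl lactone (both C9 epimers) | Cc1cc(CC[C@@H](C(C)=O)[C@]2(C)CCC(=O)OC2CI)c(O[Si](C(C)C)(C(C)C)C(C)C)c(OC)c1
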